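**Retrosynthetic overview**

1. The alkylidene butenolide (C6, C7, C11, C12, C13) is carried as a 3,4-disubstituted furan and unveiled at the end with singlet oxygen and dehydration; the C13 acetate and the C8 hydroxytiglate are attached late.
2. The oxolane hemiketal is disconnected at C1–C2: a C2 carbanion (2-bromoethyl arm on C4) attacks the C1 carbonyl of a nine-membered lactone whose ring is C1–O–C4–C5–C6–C7–C8–C9–C10.
3. That lactone comes from an eight-membered carbocyclic ketone (ring C1, C4, C5, C6, C7, C8, C9, C10) by Baeyer–Villiger insertion of oxygen between C1 and C4. This is possible because the ring oxygen of the target lies between the carbonyl-level C1 and the fully substituted C4 (which migrates, with retention), and because the C8 acyl and C13 ester groups shield the furan from peracid.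
4. The cyclooctanone comes from C4–C5 ring closure of a β-keto ester, then Pd-catalysed decarboxylative allylation (sets C4); the chain comes from Negishi acylation (C8–C9, C10 from the chiral pool) and Masamune homologation (C1–C4); the furan from a Feist–Benary synthesis.
5. Ring order: furan → eight-membered carbocycle → nine-membered oxonine lactone (ring expansion) → temporary γ-lactone C8–O–C13 → oxolane hemiketal → butenolide.

Key step: step 13

Remark: skeleton numbering is that of germacranolides (C1 hemiketal carbon, C2/C3 the oxolane CH2CH2, C4 bearing a methyl, C5 the =CH, C6–C7 the butenolide fusion, C8 acyloxy carbon, C9 CH2, C10 bearing a methyl, C11, C12 lactone C=O, C13 the CH2OAc carbon). Descriptors in descriptive names of 24–40 use this numbering; systematic names use their own locants. It is assumed that C10, α to the C1 carbonyl, keeps its configuration under the neutral or weakly basic conditions chosen.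

**Step 1**
Reactants: 1 tert-butyl 4-chloro-3-oxobutanoate; 2 ethyl 3-bromo-2-oxopropanoate
Product: 4 3-tert-butyl 4-ethyl 2-(chloromethyl)furan-3,4-dicarboxylate, via hydroxydihydrofuran 3 (not isolated)
Conditions: pyridine, THF, 0 °C → rt; then p-TsOH (cat.), CH2Cl2, rt
Reagents that add atoms: none
Why: Feist–Benary furan synthesis: the β-keto ester carbon adds to the pyruvate ketone, the enol oxygen displaces bromide, and acid-catalysed dehydration aromatises 3, which places the two esters on adjacent β-carbons and the chloromethyl group at the α-carbon.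

**Step 2**
Reactants: 4 3-tert-butyl 4-ethyl 2-(chloromethyl)furan-3,4-dicarboxylate
Product: 6 ethyl 4-(chlorocarbonyl)-5-(chloromethyl)furan-3-carboxylate, via furoic acid 5 (not isolated)
Conditions: CF3CO2H, CH2Cl2, 0 °C → rt; then (COCl)2, DMF (cat.), CH2Cl2, 0 °C → rt
Reagents that add atoms: oxalyl chloride, ClC(=O)C(Cl)=O
Why: Acidolysis of the tert-butyl ester (the ethyl ester is inert) followed by Vilsmeier-type acid chloride formation should give the bis-electrophile without touching the chloromethyl group.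

**Step 3**
Reactants: 7 (2S)-3-bromo-2-methylpropan-1-ol
Product: 8 (2S)-3-bromo-2-methylpropanoic acid
Conditions: TEMPO (cat.), PhI(OAc)2, MeCN–H2O, rt
Reagents that add atoms: water, O
Why: Oxoammonium (TEMPO) oxidation of the primary alcohol through the aldehyde hydrate under near-neutral conditions should not epimerise the α-stereocentre.

**Step 4**
Reactants: 8 (2S)-3-bromo-2-methylpropanoic acid
Product: 9 tert-butyl (2S)-3-bromo-2-methylpropanoate
Conditions: 2-methylpropene, H2SO4 (cat.), CH2Cl2, sealed tube, rt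
Reagents that add atoms: 2-methylpropene, CC(C)=C
Why: Acid-catalysed addition of the carboxylic acid to isobutene gives the ester that can later be cleaved by acid in the presence of the ethyl ester and the chloromethyl group.

**Step 5**
Reactants: 9 tert-butyl (2S)-3-bromo-2-methylpropanoate; 6 ethyl 4-(chlorocarbonyl)-5-(chloromethyl)furan-3-carboxylate
Product: 11 ethyl 4-[(3R)-4-tert-butoxy-3-methyl-4-oxobutanoyl]-5-(chloromethyl)furan-3-carboxylate, via alkylzinc bromide 10 (not isolated)
Conditions: Zn dust, LiCl, THF, 40 °C; then 6, Pd(PPh3)4 (cat.), THF, 0 °C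
Reagents that add atoms: none
Why: Zinc insertion gives a configurationally safe zinc homoenolate (stereocentre β to zinc), and Negishi acylation forms C8–C9 because zerovalent palladium inserts into the acyl chloride faster than into the furfuryl chloride.

**Step 6**
Reactants: 11 ethyl 4-[(3R)-4-tert-butoxy-3-methyl-4-oxobutanoyl]-5-(chloromethyl)furan-3-carboxylate
Product: 12 (2R)-4-[2-(chloromethyl)-4-(ethoxycarbonyl)furan-3-yl]-2-methyl-4-oxobutanoic acid
Conditions: CF3CO2H, CH2Cl2, 0 °C → rt
Reagents that add atoms: none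
Why: Acidolysis of the tert-butyl ester frees the C1 acid selectively and without base, so C10 is not enolised.

**Step 7**
Reactants: 13 2,2,5-trimethyl-1,3-dioxane-4,6-dione; 14 prop-2-en-1-ol
Product: 15 2-methyl-3-oxo-3-(prop-2-en-1-yloxy)propanoic acid
Conditions: toluene, 100 °C
Reagents that add atoms: none
Why: Alcoholysis of the Meldrum's acid derivative with loss of acetone gives the malonic half ester needed for the homologation.

**Step 8**
Reactants: 12 (2R)-4-[2-(chloromethyl)-4-(ethoxycarbonyl)furan-3-yl]-2-methyl-4-oxobutanoic acid; 15 2-methyl-3-oxo-3-(prop-2-en-1-yloxy)propanoic acid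
Product: 17 prop-2-en-1-yl (4R)-6-[2-(chloromethyl)-4-(ethoxycarbonyl)furan-3-yl]-2,4-dimethyl-3,6-dioxohexanoate (both C2 epimers), via acyl imidazole 16 (not isolated)
Conditions: 12, 1,1'-carbonyldiimidazole, THF, rt; then magnesium salt of 15 [from Mg(OEt)2], THF, rt → 40 °C; 1 M HCl work-up
Reagents that add atoms: none
Why: Masamune–Brooks homologation (C-acylation of the magnesium malonate by the acyl imidazole, then decarboxylation) forms C1–C4 under neutral conditions that should preserve C10 and spare the chloromethyl group; the new C4 centre need not be controlled.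

**Step 9**
Reactants: 17 prop-2-en-1-yl (4R)-6-[2-(chloromethyl)-4-(ethoxycarbonyl)furan-3-yl]-2,4-dimethyl-3,6-dioxohexanoate
Product: 18 3-ethyl 8-(prop-2-en-1-yl) (6R)-6,8-dimethyl-4,7-dioxo-4,5,6,7,8,9-hexahydrocycloocta[b]furan-3,8-dicarboxylate (both C8 epimers)
Conditions: Cs2CO3, NaI (cat.), MeCN, slow addition (high dilution), 50 °C
Reagents that add atoms: none
Why: Intramolecular SN2 C-alkylation of the stabilised β-keto ester anion by the furfuryl halide (iodide catalysis) closes the eight-membered carbocycle (C4–C5), helped by the rigid furan and two ring carbonyls; the weak base deprotonates only the β-keto ester, and the C4 configuration is erased in step 10.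

**Step 10**
Reactants: 18 3-ethyl 8-(prop-2-en-1-yl) (6R)-6,8-dimethyl-4,7-dioxo-4,5,6,7,8,9-hexahydrocycloocta[b]furan-3,8-dicarboxylate
Product: 19 ethyl (6R,8S)-6,8-dimethyl-4,7-dioxo-8-(prop-2-en-1-yl)-4,5,6,7,8,9-hexahydrocycloocta[b]furan-3-carboxylate
Conditions: Pd2(dba)3 (cat.), (R)-t-BuPHOX (cat.), toluene, 30 °C
Reagents that add atoms: none
Why: Decarboxylative asymmetric allylic alkylation (Tsuji type): ionisation of the allyl ester by zerovalent palladium and loss of CO2 turn both C4 epimers into one palladium enolate, and the chiral ligand (enantiomer chosen by analogy with 2-methylcycloalkanone substrates) should direct allylation to the face that gives the (8S) quaternary centre, while C10 is not enolised.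

**Step 11**
Reactants: 19 ethyl (6R,8S)-6,8-dimethyl-4,7-dioxo-8-(prop-2-en-1-yl)-4,5,6,7,8,9-hexahydrocycloocta[b]furan-3-carboxylate
Product: 21 ethyl (6R,8S)-8-(2-hydroxyethyl)-6,8-dimethyl-4,7-dioxo-4,5,6,7,8,9-hexahydrocycloocta[b]furan-3-carboxylate, via aldehyde 20 (not isolated)
Conditions: OsO4 (cat.), NaIO4, 2,6-lutidine, dioxane–H2O, rt; then NaBH(OAc)3, CH2Cl2, AcOH (cat.), 0 °C → rt
Reagents that add atoms: sodium periodate, [Na+].[O-]I(=O)(=O)=O
Why: Lemieux–Johnson cleavage of the only electron-rich alkene (the furan is doubly deactivated) removes one carbon, and NaBH(OAc)3 should reduce the aldehyde but neither ketone.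

**Step 12**
Reactants: 21 ethyl (6R,8S)-8-(2-hydroxyethyl)-6,8-dimethyl-4,7-dioxo-4,5,6,7,8,9-hexahydrocycloocta[b]furan-3-carboxylate
Product: 22 ethyl (6R,8R)-8-(2-bromoethyl)-6,8-dimethyl-4,7-dioxo-4,5,6,7,8,9-hexahydrocycloocta[b]furan-3-carboxylate
Conditions: CBr4, PPh3, CH2Cl2, 0 °C
Reagents that add atoms: tetrabromomethane, BrC(Br)(Br)Br
Why: The Appel reaction converts the primary alcohol under neutral conditions into a bromide that survives peracid and later serves as the C2 carbanion precursor.

**Step 13**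
Reactants: 22 ethyl (6R,8R)-8-(2-bromoethyl)-6,8-dimethyl-4,7-dioxo-4,5,6,7,8,9-hexahydrocycloocta[b]furan-3-carboxylate
Product: 24 keto lactone (4R,10R): furan-fused nine-membered lactone with ring C1(=O)–O–C4–C5–C6=C7–C8(=O)–C9–C10, C4 bearing CH3 and CH2CH2Br, C10 bearing CH3, CO2Et on C11, via Criegee adduct 23 (not isolated)
Conditions: (CF3CO)2O, H2O2·urea, Na2HPO4, CH2Cl2, 0 °C → rt
Reagents that add atoms: trifluoroperacetic acid (formed in the flask), OOC(=O)C(F)(F)F
Why: Baeyer–Villiger oxidation: the peracid adds to the C1 ketone to give Criegee adduct 23, whose C1–C4 bond, antiperiplanar to the O–O bond, migrates to oxygen as trifluoroacetate leaves, so one oxygen atom is inserted between C1 and C4. The closest known reaction type is the peracid ring expansion of α-quaternary cycloalkanones to lactones with migration of the more substituted carbon. The nine-membered ring C1–O–C4–C5–C6–C7–C8–C9–C10 is not closed by a cyclisation but arises from the eight-membered carbocycle of 22 by ring expansion by one atom (1,2-shift from carbon to oxygen). No new stereocentre is formed: C4 migrates with retention, so the configuration set in step 10 becomes that of the tertiary C4–O centre, and C10 is untouched. Regioselectivity (C4 over C10) rests on the higher migratory aptitude of the fully substituted C4 over the secondary C10; chemoselectivity rests on the C8 carbonyl being a poorly electrophilic vinylogous ester conjugated to the furan oxygen and on the furan being deactivated at both α-positions by the C8 acyl and C13 ester groups. The primary bromide is inert, and the Na2HPO4 buffer protects the acid-labile tertiary ester linkage once it is formed.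

**Step 14**
Reactants: 24 keto lactone (4R,10R)
Product: 26 bromo bis-lactone (4R,8S,10R): nine-membered C1(=O)–O–C4 lactone plus γ-lactone C8–O–C13(=O) fused to the furan 3,4-bond, via hydroxy ester 25 (not isolated)
Conditions: (R)-Me-CBS (cat.), BH3·SMe2, THF, −30 °C; MeOH; then PPTS (cat.), toluene, 40 °C
Reagents that add atoms: none
Why: Corey–Bakshi–Shibata reduction of the furyl ketone (furyl as the large group) should set (8S) under reagent control, and the new hydroxyl closes onto the neighbouring ethyl ester (phthalide-type lactonisation), which protects it and prevents its attack on the C1 lactone.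

**Step 15**
Reactants: 26 bromo bis-lactone (4R,8S,10R)
Product: 28 triethylsilyl ketal (1S,4S,8S,10R): 1-triethylsilyloxy-1,4-epoxide (oxolane C1–C2–C3–C4–O) bridging the nine-membered ring, γ-lactone C8–O–C13 retained, via bridged hemiketal 27 (not isolated)
Conditions: SmI2, HMPA, THF, −78 → 0 °C; aq. NH4Cl; then Et3SiOTf, 2,6-lutidine, CH2Cl2, −78 °C
Reagents that add atoms: triethylsilyl trifluoromethanesulfonate, CC[Si](CC)(CC)OS(=O)(=O)C(F)(F)F
Why: Samarium-Barbier intramolecular nucleophilic acyl substitution: the C2 organosamarium from the bromide adds 5-exo to the C1 lactone carbonyl and the tetrahedral adduct persists as the bridged hemiketal, whose C1 configuration is dictated by the cis bridge from C4; silylation then masks the hemiketal against hydride.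

**Step 16**
Reactants: 28 triethylsilyl ketal (1S,4S,8S,10R)
Product: 29 diol (1S,4S,8S,10R): CH2OH on C11, OH on C8, OSiEt3 on C1, furan intact
Conditions: LiBH4, THF–MeOH, 0 °C → rt
Reagents that add atoms: none
Why: Hydride reduction of the furan-fused γ-lactone releases the C13 primary and C8 secondary alcohols in one operation, the silyl ketal and the ethers being inert.

**Step 17**
Reactants: 29 diol (1S,4S,8S,10R)
Product: 30 C13 acetate (1S,4S,8S,10R): CH2OAc on C11, free OH on C8
Conditions: Ac2O, 2,4,6-collidine, CH2Cl2, −20 °C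
Reagents that add atoms: acetic anhydride, CC(=O)OC(C)=O
Why: Selective acylation of the unhindered primary alcohol over the hindered secondary C8 alcohol should install the C13 acetate of the target.

**Step 18**
Reactants: 31 2-(tert-butyldimethylsilyloxy)acetaldehyde; 32 ethyl 2-(triphenylphosphoranylidene)propanoate
Product: 33 ethyl (2E)-4-(tert-butyldimethylsilyloxy)-2-methylbut-2-enoate
Conditions: CH2Cl2, rt
Reagents that add atoms: none
Why: Wittig olefination with a stabilised ylide should give the (E)-trisubstituted enoate.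

**Step 19**
Reactants: 33 ethyl (2E)-4-(tert-butyldimethylsilyloxy)-2-methylbut-2-enoate
Product: 34 (2E)-4-(tert-butyldimethylsilyloxy)-2-methylbut-2-enoic acid
Conditions: LiOH, THF–H2O, rt; then 1 M HCl to pH 4
Reagents that add atoms: lithium hydroxide, [Li+].[OH-]
Why: Saponification of the ethyl ester leaves the silyl ether and the alkene geometry untouched.

**Step 20**
Reactants: 30 C13 acetate (1S,4S,8S,10R); 34 (2E)-4-(tert-butyldimethylsilyloxy)-2-methylbut-2-enoic acid
Product: 35 furan diester (1S,4S,8S,10R): CH2OAc on C11, (2E)-4-(tert-butyldimethylsilyloxy)-2-methylbut-2-enoate on C8, OSiEt3 on C1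
Conditions: DCC, DMAP (cat.), CH2Cl2, 0 °C → rt
Reagents that add atoms: none
Why: Steglich esterification acylates the only free hydroxyl (C8) with retention at C8.

**Step 21**
Reactants: 35 furan diester (1S,4S,8S,10R)
Product: 37 γ-hydroxybutenolide (C6 epimers): C12 lactone carbonyl, OH on C6, C7=C11 retained, via endoperoxide 36 (not isolated)
Conditions: O2, rose bengal (cat.), visible light, i-Pr2NEt, CH2Cl2, −78 °C → rt
Reagents that add atoms: dioxygen, O=O
Why: [4+2] photooxygenation of the now electron-rich trialkylfuran by singlet oxygen and Kornblum–DeLaMare fragmentation of the endoperoxide (the base removes the only bridgehead hydrogen, at C12) fix the carbonyl at C12 and the hydroxyl at C6; the electron-poor tiglate alkene does not react.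

**Step 22**
Reactants: 37 γ-hydroxybutenolide (C6 epimers)
Product: 39 bis-silyl ether of the target (1S,4S,8S,10R): C5=C6 alkylidene butenolide with C4 and C7 cis, via mesylate 38 (not isolated)
Conditions: MeSO2Cl, Et3N, CH2Cl2, −20 → 0 °C
Reagents that add atoms: none
Why: Dehydration of the pseudo-acid hydroxyl through its mesylate (ionisation to the 2-oxyfuranylium ion, loss of a C5 proton) gives the γ-alkylidene butenolide; C7 has no hydrogen, and the medium ring imposes the geometry with C4 and C7 cis.

**Step 23**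
Reactants: 39 bis-silyl ether of the target
Product: 40 (1R,4S,8S,10R)-13-acetoxy-1-hydroxy-8-[(2E)-4-hydroxy-2-methylbut-2-enoyloxy]-1,4-epoxygermacra-5,7(11)-dien-12,6-olide (target, CNP0154520.2)
Conditions: HF·pyridine, pyridine, THF, 0 °C
Reagents that add atoms: none
Why: Buffered fluoride desilylation removes the triethylsilyl ketal and the tert-butyldimethylsilyl ether without touching the acetate, the enoate or the alkylidene butenolide.

**Compound list**

1 | tert-butyl 4-chloro-3-oxobutanoate | CC(C)(C)OC(=O)CC(=O)CCl | starting material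
2 | ethyl 3-bromo-2-oxopropanoate | CCOC(=O)C(=O)CBr | starting material
3 | 3-tert-butyl 4-ethyl 2-(chloromethyl)-4-hydroxy-4,5-dihydrofuran-3,4-dicarboxylate (racemic) | CCOC(=O)C1(O)COC(CCl)=C1C(=O)OC(C)(C)C | intermediate
4 | 3-tert-butyl 4-ethyl 2-(chloromethyl)furan-3,4-dicarboxylate | CCOC(=O)c1coc(CCl)c1C(=O)OC(C)(C)C | intermediate
5 | 2-(chloromethyl)-4-(ethoxycarbonyl)furan-3-carboxylic acid | CCOC(=O)c1coc(CCl)c1C(=O)O | intermediate
6 | ethyl 4-(chlorocarbonyl)-5-(chloromethyl)furan-3-carboxylate | CCOC(=O)c1coc(CCl)c1C(Cl)=O | intermediate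
7 | (2S)-3-bromo-2-methylpropan-1-ol | OC[C@H](C)CBr | starting material
8 | (2S)-3-bromo-2-methylpropanoic acid | OC(=O)[C@H](C)CBr | intermediate
9 | tert-butyl (2S)-3-bromo-2-methylpropanoate | CC(C)(C)OC(=O)[C@H](C)CBr | intermediate
10 | [(2S)-3-tert-butoxy-2-methyl-3-oxopropyl]zinc bromide | CC(C)(C)OC(=O)[C@H](C)C[Zn]Br | intermediate
11 | ethyl 4-[(3R)-4-tert-butoxy-3-methyl-4-oxobutanoyl]-5-(chloromethyl)furan-3-carboxylate | CCOC(=O)c1coc(CCl)c1C(=O)C[C@@H](C)C(=O)OC(C)(C)C | intermediate
12 | (2R)-4-[2-(chloromethyl)-4-(ethoxycarbonyl)furan-3-yl]-2-methyl-4-oxobutanoic acid | CCOC(=O)c1coc(CCl)c1C(=O)C[C@@H](C)C(=O)O | intermediate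
13 | 2,2,5-trimethyl-1,3-dioxane-4,6-dione | CC1C(=O)OC(C)(C)OC1=O | starting material
14 | prop-2-en-1-ol | C=CCO | starting material
15 | 2-methyl-3-oxo-3-(prop-2-en-1-yloxy)propanoic acid (racemic) | CC(C(=O)O)C(=O)OCC=C | intermediate
16 | ethyl 5-(chloromethyl)-4-[(3R)-4-(imidazol-1-yl)-3-methyl-4-oxobutanoyl]furan-3-carboxylate | CCOC(=O)c1coc(CCl)c1C(=O)C[C@@H](C)C(=O)n1ccnc1 | intermediate
17 | prop-2-en-1-yl (4R)-6-[2-(chloromethyl)-4-(ethoxycarbonyl)furan-3-yl]-2,4-dimethyl-3,6-dioxohexanoate (C2 epimers) | CCOC(=O)c1coc(CCl)c1C(=O)C[C@@H](C)C(=O)C(C)C(=O)OCC=C | intermediate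
18 | 3-ethyl 8-(prop-2-en-1-yl) (6R)-6,8-dimethyl-4,7-dioxo-4,5,6,7,8,9-hexahydrocycloocta[b]furan-3,8-dicarboxylate (C8 epimers) | CCOC(=O)c1c2c(CC(C)(C(=O)OCC=C)C(=O)[C@H](C)CC2=O)oc1 | intermediate
19 | ethyl (6R,8S)-6,8-dimethyl-4,7-dioxo-8-(prop-2-en-1-yl)-4,5,6,7,8,9-hexahydrocycloocta[b]furan-3-carboxylate | CCOC(=O)c1c2c(C[C@](C)(CC=C)C(=O)[C@H](C)CC2=O)oc1 | intermediate
20 | ethyl (6R,8R)-6,8-dimethyl-4,7-dioxo-8-(2-oxoethyl)-4,5,6,7,8,9-hexahydrocycloocta[b]furan-3-carboxylate | CCOC(=O)c1c2c(C[C@](C)(CC=O)C(=O)[C@H](C)CC2=O)oc1 | intermediate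
21 | ethyl (6R,8S)-8-(2-hydroxyethyl)-6,8-dimethyl-4,7-dioxo-4,5,6,7,8,9-hexahydrocycloocta[b]furan-3-carboxylate | CCOC(=O)c1c2c(C[C@](C)(CCO)C(=O)[C@H](C)CC2=O)oc1 | intermediate
22 | ethyl (6R,8R)-8-(2-bromoethyl)-6,8-dimethyl-4,7-dioxo-4,5,6,7,8,9-hexahydrocycloocta[b]furan-3-carboxylate | CCOC(=O)c1c2c(C[C@](C)(CCBr)C(=O)[C@H](C)CC2=O)oc1 | intermediate
23 | ethyl (6R,8R)-8-(2-bromoethyl)-7-hydroxy-6,8-dimethyl-4-oxo-7-(trifluoroacetylperoxy)-4,5,6,7,8,9-hexahydrocycloocta[b]furan-3-carboxylate (Criegee adduct, C7 epimers) | CCOC(=O)c1c2c(C[C@](C)(CCBr)C(O)(OOC(=O)C(F)(F)F)[C@H](C)CC2=O)oc1 | intermediate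
24 | keto lactone (4R,10R): furan-fused nine-membered lactone, ring C1(=O)–O–C4–C5–C6=C7–C8(=O)–C9–C10; C4: CH3, CH2CH2Br; C10: CH3; C11: CO2Et | CCOC(=O)c1c2c(C[C@](C)(CCBr)OC(=O)[C@H](C)CC2=O)oc1 | intermediate
25 | hydroxy ester (4R,8S,10R): as 24 with C8 carbinol | CCOC(=O)c1c2c(C[C@](C)(CCBr)OC(=O)[C@H](C)C[C@@H]2O)oc1 | intermediate
26 | bromo bis-lactone (4R,8S,10R): nine-membered C1–O–C4 lactone and γ-lactone C8–O–C13(=O) on the furan | O=C1c2c3c(C[C@](C)(CCBr)OC(=O)[C@H](C)C[C@@H]3O1)oc2 | intermediate
27 | bridged hemiketal (1R,4S,8S,10R): 1-hydroxy-1,4-epoxide, γ-lactone C8–O–C13 | O=C1c2c3c(C[C@]4(C)CC[C@@](O)(O4)[C@H](C)C[C@@H]3O1)oc2 | intermediate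
28 | triethylsilyl ketal of 27 (1S,4S,8S,10R) | O=C1c2c3c(C[C@]4(C)CC[C@@](O[Si](CC)(CC)CC)(O4)[C@H](C)C[C@@H]3O1)oc2 | intermediate
29 | diol (1S,4S,8S,10R): C13 CH2OH, C8 OH, C1 OSiEt3 | OCc1c2c(C[C@]3(C)CC[C@@](O[Si](CC)(CC)CC)(O3)[C@H](C)C[C@@H]2O)oc1 | intermediate
30 | C13 acetate (1S,4S,8S,10R), C8 OH | CC(=O)OCc1c2c(C[C@]3(C)CC[C@@](O[Si](CC)(CC)CC)(O3)[C@H](C)C[C@@H]2O)oc1 | intermediate
31 | 2-(tert-butyldimethylsilyloxy)acetaldehyde | O=CCO[Si](C)(C)C(C)(C)C | starting material
32 | ethyl 2-(triphenylphosphoranylidene)propanoate | CCOC(=O)C(C)=P(c1ccccc1)(c1ccccc1)c1ccccc1 | starting material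
33 | ethyl (2E)-4-(tert-butyldimethylsilyloxy)-2-methylbut-2-enoate | CCOC(=O)/C(C)=C/CO[Si](C)(C)C(C)(C)C | intermediate
34 | (2E)-4-(tert-butyldimethylsilyloxy)-2-methylbut-2-enoic acid | OC(=O)/C(C)=C/CO[Si](C)(C)C(C)(C)C | intermediate
35 | furan diester (1S,4S,8S,10R): C13 OAc, C8 silyloxytiglate, C1 OSiEt3 | CC(=O)OCc1c2c(C[C@]3(C)CC[C@@](O[Si](CC)(CC)CC)(O3)[C@H](C)C[C@@H]2OC(=O)/C(C)=C/CO[Si](C)(C)C(C)(C)C)oc1 | intermediate
36 | furan endoperoxide of 35 (peroxide bridge C6–O–O–C12) | CC(=O)OCC1=C2C3(C[C@]4(C)CC[C@@](O[Si](CC)(CC)CC)(O4)[C@H](C)C[C@@H]2OC(=O)/C(C)=C/CO[Si](C)(C)C(C)(C)C)OOC1O3 | intermediate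
37 | γ-hydroxybutenolide (1S,4S,8S,10R; C6 epimers): 6-hydroxy-12,6-olide, 7(11)-ene | CC(=O)OCC1=C2C(O)(C[C@]3(C)CC[C@@](O[Si](CC)(CC)CC)(O3)[C@H](C)C[C@@H]2OC(=O)/C(C)=C/CO[Si](C)(C)C(C)(C)C)OC1=O | intermediate
38 | C6 methanesulfonate of 37 | CC(=O)OCC1=C2C(OS(C)(=O)=O)(C[C@]3(C)CC[C@@](O[Si](CC)(CC)CC)(O3)[C@H](C)C[C@@H]2OC(=O)/C(C)=C/CO[Si](C)(C)C(C)(C)C)OC1=O | intermediate
39 | bis-silyl ether of the target (1S,4S,8S,10R): C1 OSiEt3, tiglate O-SiMe2t-Bu | CC(=O)OCC1=C2/C(=C\[C@]3(C)CC[C@@](O[Si](CC)(CC)CC)(O3)[C@H](C)C[C@@H]2OC(=O)/C(C)=C/CO[Si](C)(C)C(C)(C)C)OC1=O | intermediate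
40 | (1R,4S,8S,10R)-13-acetoxy-1-hydroxy-8-[(2E)-4-hydroxy-2-methylbut-2-enoyloxy]-1,4-epoxygermacra-5,7(11)-dien-12,6-olide | CC(=O)OCC1=C2/C(=C\[C@]3(C)CC[C@@](O)(O3)[C@H](C)C[C@@H]2OC(=O)/C(C)=C/CO)OC1=O | target

**Totals**

Total step count: 23. Longest linear sequence: 18 steps (1, 2, 5, 6, 8–17, 20–23).

**Steps most likely to fail, each with a fallback**

Step 13 (ring expansion). The peracid may oxidise the furan or the C8 ketone, or the secondary C10 may migrate in place of C4. The fallback inserts the oxygen by a radical route and a peroxide ring contraction. It sets out from 22: Corey–Bakshi–Shibata reduction of the C8 ketone and lactonisation onto the ethyl ester, as in step 14, should give keto bromide γ-lactone F1. A samarium-Barbier cyclisation (SmI2, HMPA) of the bromide onto the C1 ketone should give ring-fusion cyclobutanol F2. Aerobic oxidation with Co(acac)2 under O2 (alkoxy radical, β-scission of the strained C1–C4 bond to the tertiary C4 radical, capture of O2) should give 1,2-dioxan-3-ol F3, in which a ten-membered peroxide ring C1–O–O–C4 spans the former carbocycle. PPh3 then removes one peroxide oxygen and the resulting hydroxy ketone closes to hemiketal 27, where the route is rejoined before the silylation of step 15. The price is that the C4 configuration is decided at oxygen capture rather than by a stereoretentive shift, so C4 epimers may have to be separated at 28.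

Step 9 (eight-membered ring closure). Intermolecular alkylation (oligomers) or O-alkylation may outrun the C-alkylation at C4–C5. The fallback closes the ring at the C1–C4 bond by acylation instead. It sets out from 12: allyl tert-butyl malonate F4 (from tert-butyl hydrogen malonate, allyl bromide, K2CO3) is alkylated by the chloromethyl group of 12 (NaH, THF) to give malonate acid F5. The C1 acid is turned into its chloride with 1-chloro-N,N,2-trimethylprop-1-en-1-amine and cyclised by soft enolisation (MgCl2, Et3N, MeCN, high dilution) to the ring acyl malonate F6. CF3CO2H removes the tert-butyl ester with loss of CO2 to give the ring β-keto ester F7 (hydrogen on the former malonate carbon), and C-methylation (MeI, K2CO3, acetone) returns to 18.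

Step 15 (oxolane closure). Electron transfer to the furan-conjugated γ-lactone or over-reduction of the adduct may compete with the acyl substitution. The fallback replaces the organosamarium by a stabilised carbanion. It sets out from 26: displacement of bromide with NaNO2 (DMF, phloroglucinol) gives nitro bis-lactone F8; DBU then promotes intramolecular acylation of the nitronate by the C1 lactone carbonyl (5-exo) to give α-nitro hemiketal F9; radical denitration of its α-nitro ketone tautomer (Bu3SnH, AIBN, benzene, 80 °C) gives 27, where the route is rejoined before silylation.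

**Further compounds**

F1 | step 13 | keto bromide γ-lactone: 22 with the C8 ketone reduced (8S) and lactonised onto C13, C1 ketone kept | O=C1c2c3c(C[C@](C)(CCBr)C(=O)[C@H](C)C[C@@H]3O1)oc2
F2 | step 13 | ring-fusion cyclobutanol: bicyclo[6.2.0] carbocycle with C1(OH)–C2 bond formed, γ-lactone C8–O–C13 | O=C1c2c3c(C[C@]4(C)CCC4(O)[C@H](C)C[C@@H]3O1)oc2
F3 | step 13 | 1,2-dioxan-3-ol: peroxide bridge C1(OH)–O–O–C4 across the ten-membered carbocycle, γ-lactone C8–O–C13 | O=C1c2c3c(C[C@]4(C)CCC(O)(OO4)[C@H](C)C[C@@H]3O1)oc2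
F4 | step 9 | tert-butyl prop-2-en-1-yl propanedioate | C=CCOC(=O)CC(=O)OC(C)(C)C
F5 | step 9 | malonate acid: 12 with the chloromethyl group replaced by CH2CH(CO2allyl)(CO2t-Bu) | CCOC(=O)c1coc(CC(C(=O)OCC=C)C(=O)OC(C)(C)C)c1C(=O)C[C@@H](C)C(=O)O
F6 | step 9 | ring acyl malonate: 8-tert-butyl 3-ethyl 8-(prop-2-en-1-yl) (6R)-6-methyl-4,7-dioxo-4,5,6,7,8,9-hexahydrocycloocta[b]furan-3,8,8-tricarboxylate | CCOC(=O)c1c2c(CC(C(=O)OCC=C)(C(=O)OC(C)(C)C)C(=O)[C@H](C)CC2=O)oc1
F7 | step 9 | 3-ethyl 8-(prop-2-en-1-yl) (6R)-6-methyl-4,7-dioxo-4,5,6,7,8,9-hexahydrocycloocta[b]furan-3,8-dicarboxylate (C8 epimers) | CCOC(=O)c1c2c(CC(C(=O)OCC=C)C(=O)[C@H](C)CC2=O)oc1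
F8 | step 15 | nitro bis-lactone: 26 with CH2CH2NO2 in place of CH2CH2Br | O=C1c2c3c(C[C@](C)(CC[N+](=O)[O-])OC(=O)[C@H](C)C[C@@H]3O1)oc2
F9 | step 15 | α-nitro hemiketal: 27 bearing NO2 on C2 (C2 epimers) | O=C1c2c3c(C[C@]4(C)CC([N+](=O)[O-])[C@@](O)(O4)[C@H](C)C[C@@H]3O1)oc2
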